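**Plan**

1. Retrosynthesis: the three aryl O–Si bonds are cut first. Ring C is then cut at O1–C2 and C4–C4a together, which leads back to an aryl (E)-cinnamate with the cinnamoyl group on O1 and iodine on C4a. Further cuts are the ester C–O bond, the C4a–I bond, the C8–CH2 bond (Negishi) and the C2″–C3″ bond of the side chain (auxiliary alkylation).
2. Forward: the (S)-lavandulyl iodide is made and joined to C8 of a symmetric 2-iodo-5-methoxyresorcinol bis-MOM ether. Ring A is then iodinated at the future C4a, unmasked, silylated at the future 7-OH and esterified with the ring B cinnamic acid. Rings A and B are bought in, ring C arises in the key step, and desilylation ends the route.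
3. Enabling feature: O1 on C8a lies ortho to C4a, and the other neighbour of C4a, C5, carries only OMe. A cinnamoyl group parked on O1 can therefore be handed to C4a, and O1 alone can then close onto C2 of the enone set free. This is the chalcone-to-flavanone step of the biosynthesis, run on silylated kuraridin. The 2-alkyl-5-methoxyresorcinol core is symmetric, so regiochemistry on ring A costs nothing.
4. Stereochemistry: C2″ (R) comes from the oxazolidinone-controlled α-alkylation of a dienolate; C2 (S) comes from catalyst control in the oxa-Michael half of the key step.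

Key step: step 14

Abbreviations: MOM = methoxymethyl; TIPS = tri(propan-2-yl)silyl; Lav = (2R)-5-methyl-2-(prop-1-en-2-yl)hex-4-enyl; cinchona-TU = the [3,5-bis(trifluoromethyl)phenyl]thiourea of 9-amino-9-deoxy-9-epi-quinine or -quinidine.

The pseudoenantiomer of cinchona-TU that favours the (2S) series is fixed in a trial on a model 2′-hydroxy-6′-methoxychalcone and the route is written for it.

**Route**

Step 1
Reactants: 1 (4S)-4-benzyl-1,3-oxazolidin-2-one; 2 3-methylbut-2-enoyl chloride
Product: 4 (4S)-4-benzyl-3-(3-methylbut-2-enoyl)-1,3-oxazolidin-2-one, via lithium oxazolidinide 3 (not isolated)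
Conditions: n-BuLi, THF, −78 °C; then 2, −78 → 0 °C
Reagents that add atoms: none
Why: N-acylation of the lithiated Evans oxazolidinone with the acid chloride is fast at −78 °C and avoids the vinylketene pathway that amine bases open with this acid chloride.

Step 2
Reactants: 4 (4S)-4-benzyl-3-(3-methylbut-2-enoyl)-1,3-oxazolidin-2-one; 5 1-bromo-3-methylbut-2-ene
Product: 7 (4S)-4-benzyl-3-[(2S)-5-methyl-2-(prop-1-en-2-yl)hex-4-enoyl]-1,3-oxazolidin-2-one, via sodium dienolate 6 (not isolated)
Conditions: NaN(SiMe3)2, THF, −78 °C; then 5, −78 → −40 °C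
Reagents that add atoms: none
Why: Evans asymmetric alkylation in its deconjugative form: γ-deprotonation gives the chelated (Z)-dienolate, which the allylic bromide attacks at the α-carbon on the face opposite the benzyl group, setting the (2S) centre and moving the alkene into the isopropenyl position.

Step 3
Reactants: 7 (4S)-4-benzyl-3-[(2S)-5-methyl-2-(prop-1-en-2-yl)hex-4-enoyl]-1,3-oxazolidin-2-one
Product: 8 (2S)-5-methyl-2-(prop-1-en-2-yl)hex-4-en-1-ol
Conditions: LiBH4, H2O (1 equiv), Et2O, 0 °C
Reagents that add atoms: none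
Why: Reductive cleavage of the N-acyl oxazolidinone by borohydride gives the primary alcohol and releases the auxiliary without touching the epimerisable β,γ-unsaturated centre.

Step 4
Reactants: 8 (2S)-5-methyl-2-(prop-1-en-2-yl)hex-4-en-1-ol
Product: 9 (3S)-3-(iodomethyl)-2,6-dimethylhepta-1,5-diene
Conditions: PPh3, I2, imidazole, CH2Cl2, 0 °C → rt
Reagents that add atoms: iodine, II
Why: Appel-type iodination substitutes the primary hydroxyl by SN2 at a carbon that is not stereogenic, the iodine being bound as the phosphonium salt before it can add to the alkenes.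

Step 5
Reactants: 10 5-methoxybenzene-1,3-diol
Product: 11 1-methoxy-3,5-bis(methoxymethoxy)benzene
Conditions: MOMCl, iPr2NEt, CH2Cl2, 0 °C → rt
Reagents that add atoms: chloromethyl methyl ether, COCCl
Why: O-alkylation of both phenols (Williamson type) with the reactive α-chloro ether installs the acetal groups that direct the two later lithiations.

Step 6
Reactants: 11 1-methoxy-3,5-bis(methoxymethoxy)benzene
Product: 13 2-iodo-5-methoxy-1,3-bis(methoxymethoxy)benzene, via aryllithium 12 (not isolated)
Conditions: n-BuLi, THF, 0 °C; then I2, −78 °C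
Reagents that add atoms: iodine, II
Why: Directed ortho-metalation takes place at C2, the position flanked by both coordinating OMOM groups, and iodinolysis of the aryllithium gives the aryl iodide.

Step 7
Reactants: 9 (3S)-3-(iodomethyl)-2,6-dimethylhepta-1,5-diene; 13 2-iodo-5-methoxy-1,3-bis(methoxymethoxy)benzene
Product: 15 5-methoxy-1,3-bis(methoxymethoxy)-2-Lav-benzene, via alkylzinc iodide 14 (not isolated)
Conditions: 9, Zn dust, LiCl, THF, 35 °C; then 13, Pd(OAc)2 (3 mol%), SPhos (6 mol%), 50 °C
Reagents that add atoms: none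
Why: Negishi cross-coupling: zinc inserts into the primary C–I bond and the bulky biarylphosphine palladium catalyst couples the primary alkylzinc with the doubly ortho-substituted aryl iodide faster than β-hydride elimination, the centre β to zinc taking no part.

Step 8
Reactants: 15 5-methoxy-1,3-bis(methoxymethoxy)-2-Lav-benzene
Product: 17 4-iodo-5-methoxy-1,3-bis(methoxymethoxy)-2-Lav-benzene, via aryllithium 16 (not isolated)
Conditions: n-BuLi, THF, 0 °C; then ICH2CH2I, −78 °C → rt
Reagents that add atoms: 1,2-diiodoethane, ICCI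
Why: Second directed ortho-metalation at the only kind of ring C–H left (between OMOM and OMe, both such positions being equivalent), followed by iodination with an iodine source that does not attack the alkenes.

Step 9
Reactants: 17 4-iodo-5-methoxy-1,3-bis(methoxymethoxy)-2-Lav-benzene
Product: 18 4-iodo-5-methoxy-2-Lav-benzene-1,3-diol
Conditions: HCl (cat.), MeOH, rt
Reagents that add atoms: none
Why: Acid-catalysed transacetalisation to methanol cleaves aryl MOM ethers at room temperature, conditions that ortho-prenyl-type phenols normally survive.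

Step 10
Reactants: 18 4-iodo-5-methoxy-2-Lav-benzene-1,3-diol
Product: 19 2-iodo-3-methoxy-6-Lav-5-(TIPS-oxy)phenol
Conditions: TIPSCl (1.05 equiv), imidazole, CH2Cl2, 0 °C
Reagents that add atoms: chlorotri(propan-2-yl)silane, CC(C)[Si](Cl)(C(C)C)C(C)C
Why: Site-selective silylation: the bulky silyl chloride should react at the hydroxyl flanked by CH2 and H and not at the one buttressed by iodine and CH2.

Step 11
Reactants: 20 2,4-dihydroxybenzaldehyde
Product: 21 2,4-bis(TIPS-oxy)benzaldehyde
Conditions: TIPSCl (2.4 equiv), imidazole, DMF, rt → 40 °C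
Reagents that add atoms: chlorotri(propan-2-yl)silane, CC(C)[Si](Cl)(C(C)C)C(C)C
Why: Imidazole-promoted silylation of both phenols gives ethers that withstand organolithium reagents and are removed by fluoride at the end.

Step 12
Reactants: 21 2,4-bis(TIPS-oxy)benzaldehyde; 22 2-(diethoxyphosphoryl)acetic acid
Product: 24 (2E)-3-[2,4-bis(TIPS-oxy)phenyl]prop-2-enoic acid, via dilithio phosphonoacetate 23 (not isolated)
Conditions: 22, n-BuLi (2.1 equiv), THF, −78 °C; then 21, −78 °C → rt; 1 M HCl (work-up)
Reagents that add atoms: none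
Why: Horner–Wadsworth–Emmons olefination with the dianion of the phosphonoacetic acid gives the (E)-cinnamic acid directly, so no ester hydrolysis endangers the silyl ethers.

Step 13
Reactants: 19 2-iodo-3-methoxy-6-Lav-5-(TIPS-oxy)phenol; 24 (2E)-3-[2,4-bis(TIPS-oxy)phenyl]prop-2-enoic acid
Product: 25 2-iodo-3-methoxy-6-Lav-5-(TIPS-oxy)phenyl (2E)-3-[2,4-bis(TIPS-oxy)phenyl]prop-2-enoate
Conditions: EDC·HCl, DMAP, CH2Cl2, rt
Reagents that add atoms: none
Why: Steglich-type esterification (carbodiimide/DMAP) acylates the remaining hindered but acidic phenol and parks the cinnamoyl group on the future O1.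

Step 14
Reactants: 25 2-iodo-3-methoxy-6-Lav-5-(TIPS-oxy)phenyl (2E)-3-[2,4-bis(TIPS-oxy)phenyl]prop-2-enoate
Product: 29 (2S)-2-[2,4-bis(TIPS-oxy)phenyl]-5-methoxy-8-Lav-7-(TIPS-oxy)-2,3-dihydro-4H-chromen-4-one, via aryllithium 26 (not isolated), via lithium oxidochalcone 27 (not isolated), via hydroxychalcone 28 (not isolated)
Conditions: t-BuLi (2.05 equiv), Et2O/pentane, −100 → −40 °C; AcOH (1.0 equiv); solvent exchange to toluene in the same flask; cinchona-TU (10 mol%, pseudoenantiomer chosen for the C2 configuration of 29), −20 °C → rt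
Reagents that add atoms: none
Why: Iodine–lithium exchange at the future C4a outruns addition of t-BuLi to the ester at −100 °C, and the aryllithium attacks the ester carbonyl held next to it, passing through a four-membered alkoxide that collapses to the lithium 2′-oxidochalcone (anionic Fries rearrangement, a 1,3 O→C acyl shift that forms C4–C4a and frees O1); after neutralisation the bifunctional thiourea–quinuclidine catalyst adds O1 to C2 (oxa-Michael addition, forming O1–C2). The closest known reactions are the halogen–metal-exchange-initiated anionic Fries rearrangement of ortho-haloaryl esters and the cinchona-thiourea-catalysed, chalcone-isomerase-like cyclisation of 2′-hydroxychalcones to flavanones. Ring C is the only ring closed, in the 6-endo-trig mode by attack of the phenolic oxygen on the β-carbon of the enone. The new centre C2 is under catalyst control: the thiourea binds the ketone oxygen while the quinuclidine nitrogen holds the phenol, so O1 reaches one face of C2, and the distant side-chain centre has no say. The step needs acyl transfer to carbon instead of conjugate C-alkylation, closure through the right oxygen, and no racemic background: the ester tether and the position of iodine send the acyl group only to C4a, the C5 methoxy group leaves O1 as the only ortho oxygen, and the lithium phenoxide of the unactivated enone does not cyclise until it is protonated in the presence of the catalyst. No acid stronger than one equivalent of acetic acid is present, so the diene of the side chain is not at risk.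

Step 15
Reactants: 29 (2S)-2-[2,4-bis(TIPS-oxy)phenyl]-5-methoxy-8-Lav-7-(TIPS-oxy)-2,3-dihydro-4H-chromen-4-one
Product: 30 kurarinone
Conditions: TBAF (3.3 equiv), AcOH (3.3 equiv), THF, 0 °C
Reagents that add atoms: none
Why: Fluoride-mediated cleavage of the three aryl silyl ethers, buffered with acetic acid so that no phenoxide opens ring C and epimerises C2.

**Compound list**

1 | (4S)-4-benzyl-1,3-oxazolidin-2-one | O=C1OC[C@H](Cc2ccccc2)N1 | starting material
2 | 3-methylbut-2-enoyl chloride | CC(C)=CC(=O)Cl | starting material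
3 | lithium (4S)-4-benzyl-2-oxo-1,3-oxazolidin-3-ide | O=C1OC[C@H](Cc2ccccc2)N1[Li] | intermediate
4 | (4S)-4-benzyl-3-(3-methylbut-2-enoyl)-1,3-oxazolidin-2-one | CC(C)=CC(=O)N1[C@@H](Cc2ccccc2)COC1=O | intermediate
5 | 1-bromo-3-methylbut-2-ene (prenyl bromide) | CC(C)=CCBr | starting material
6 | sodium (Z)-dienolate of 4 (O and isopropenyl cis) | C=C(C)/C=C(\O[Na])N1[C@@H](Cc2ccccc2)COC1=O | intermediate
7 | (4S)-4-benzyl-3-[(2S)-5-methyl-2-(prop-1-en-2-yl)hex-4-enoyl]-1,3-oxazolidin-2-one | C=C(C)[C@H](CC=C(C)C)C(=O)N1[C@@H](Cc2ccccc2)COC1=O | intermediate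
8 | (2S)-5-methyl-2-(prop-1-en-2-yl)hex-4-en-1-ol, (S)-lavandulol | C=C(C)[C@H](CC=C(C)C)CO | intermediate
9 | (3S)-3-(iodomethyl)-2,6-dimethylhepta-1,5-diene, (S)-lavandulyl iodide | C=C(C)[C@H](CC=C(C)C)CI | intermediate
10 | 5-methoxybenzene-1,3-diol | COc1cc(O)cc(O)c1 | starting material
11 | 1-methoxy-3,5-bis(methoxymethoxy)benzene | COCOc1cc(OC)cc(OCOC)c1 | intermediate
12 | [4-methoxy-2,6-bis(methoxymethoxy)phenyl]lithium | COCOc1cc(OC)cc(OCOC)c1[Li] | intermediate
13 | 2-iodo-5-methoxy-1,3-bis(methoxymethoxy)benzene | COCOc1cc(OC)cc(OCOC)c1I | intermediate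
14 | [(2S)-5-methyl-2-(prop-1-en-2-yl)hex-4-enyl]zinc iodide | C=C(C)[C@H](CC=C(C)C)C[Zn]I | intermediate
15 | 5-methoxy-1,3-bis(methoxymethoxy)-2-[(2R)-5-methyl-2-(prop-1-en-2-yl)hex-4-enyl]benzene | C=C(C)[C@H](CC=C(C)C)Cc1c(OCOC)cc(OC)cc1OCOC | intermediate
16 | 4-lithio derivative of 15 (lithium between OMOM and OMe) | C=C(C)[C@H](CC=C(C)C)Cc1c(OCOC)cc(OC)c([Li])c1OCOC | intermediate
17 | 4-iodo-5-methoxy-1,3-bis(methoxymethoxy)-2-[(2R)-5-methyl-2-(prop-1-en-2-yl)hex-4-enyl]benzene | C=C(C)[C@H](CC=C(C)C)Cc1c(OCOC)cc(OC)c(I)c1OCOC | intermediate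
18 | 4-iodo-5-methoxy-2-[(2R)-5-methyl-2-(prop-1-en-2-yl)hex-4-enyl]benzene-1,3-diol | C=C(C)[C@H](CC=C(C)C)Cc1c(O)cc(OC)c(I)c1O | intermediate
19 | 2-iodo-3-methoxy-6-[(2R)-5-methyl-2-(prop-1-en-2-yl)hex-4-enyl]-5-[tri(propan-2-yl)silyloxy]phenol | C=C(C)[C@H](CC=C(C)C)Cc1c(O[Si](C(C)C)(C(C)C)C(C)C)cc(OC)c(I)c1O | intermediate
20 | 2,4-dihydroxybenzaldehyde | O=Cc1ccc(O)cc1O | starting material
21 | 2,4-bis[tri(propan-2-yl)silyloxy]benzaldehyde | O=Cc1ccc(O[Si](C(C)C)(C(C)C)C(C)C)cc1O[Si](C(C)C)(C(C)C)C(C)C | intermediate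
22 | 2-(diethoxyphosphoryl)acetic acid | CCOP(=O)(CC(=O)O)OCC | starting material
23 | lithium 2-(diethoxyphosphoryl)-2-lithioacetate | CCOP(=O)(OCC)C([Li])C(=O)O[Li] | intermediate
24 | (2E)-3-{2,4-bis[tri(propan-2-yl)silyloxy]phenyl}prop-2-enoic acid | OC(=O)/C=C/c1ccc(O[Si](C(C)C)(C(C)C)C(C)C)cc1O[Si](C(C)C)(C(C)C)C(C)C | intermediate
25 | 2-iodo-3-methoxy-6-[(2R)-5-methyl-2-(prop-1-en-2-yl)hex-4-enyl]-5-[tri(propan-2-yl)silyloxy]phenyl (2E)-3-{2,4-bis[tri(propan-2-yl)silyloxy]phenyl}prop-2-enoate | C=C(C)[C@H](CC=C(C)C)Cc1c(O[Si](C(C)C)(C(C)C)C(C)C)cc(OC)c(I)c1OC(=O)/C=C/c1ccc(O[Si](C(C)C)(C(C)C)C(C)C)cc1O[Si](C(C)C)(C(C)C)C(C)C | intermediate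
26 | aryllithium from 25 (lithium in place of iodine) | C=C(C)[C@H](CC=C(C)C)Cc1c(O[Si](C(C)C)(C(C)C)C(C)C)cc(OC)c([Li])c1OC(=O)/C=C/c1ccc(O[Si](C(C)C)(C(C)C)C(C)C)cc1O[Si](C(C)C)(C(C)C)C(C)C | intermediate
27 | lithium phenoxide of chalcone 28 | C=C(C)[C@H](CC=C(C)C)Cc1c(O[Si](C(C)C)(C(C)C)C(C)C)cc(OC)c(C(=O)/C=C/c2ccc(O[Si](C(C)C)(C(C)C)C(C)C)cc2O[Si](C(C)C)(C(C)C)C(C)C)c1O[Li] | intermediate
28 | (2E)-1-{2-hydroxy-6-methoxy-3-[(2R)-5-methyl-2-(prop-1-en-2-yl)hex-4-enyl]-4-[tri(propan-2-yl)silyloxy]phenyl}-3-{2,4-bis[tri(propan-2-yl)silyloxy]phenyl}prop-2-en-1-one (tris-TIPS kuraridin) | C=C(C)[C@H](CC=C(C)C)Cc1c(O[Si](C(C)C)(C(C)C)C(C)C)cc(OC)c(C(=O)/C=C/c2ccc(O[Si](C(C)C)(C(C)C)C(C)C)cc2O[Si](C(C)C)(C(C)C)C(C)C)c1O | intermediate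
29 | (2S)-2-{2,4-bis[tri(propan-2-yl)silyloxy]phenyl}-5-methoxy-8-[(2R)-5-methyl-2-(prop-1-en-2-yl)hex-4-enyl]-7-[tri(propan-2-yl)silyloxy]-2,3-dihydro-4H-chromen-4-one | C=C(C)[C@H](CC=C(C)C)Cc1c(O[Si](C(C)C)(C(C)C)C(C)C)cc(OC)c2c1O[C@H](c1ccc(O[Si](C(C)C)(C(C)C)C(C)C)cc1O[Si](C(C)C)(C(C)C)C(C)C)CC2=O | intermediate
30 | kurarinone, (2S)-2-(2,4-dihydroxyphenyl)-7-hydroxy-5-methoxy-8-[(2R)-5-methyl-2-(prop-1-en-2-yl)hex-4-enyl]-2,3-dihydro-4H-chromen-4-one | C=C(C)[C@H](CC=C(C)C)Cc1c(O)cc(OC)c2c1O[C@H](c1ccc(O)cc1O)CC2=O | target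

**Count and risks**

Total step count: 15. Longest linear sequence: 11 steps (steps 1–4, 7–10, 13–15).

Steps most likely to fail:

1. Step 14. t-BuLi may add to the aryl enoate in competition with iodine–lithium exchange, and the ring closure may show poor facial selectivity at C2. The fallback is stepwise and sets out from 19 and 24. Acid 24 is converted into the Weinreb amide F1 (MeNHOMe·HCl, EDC·HCl, DMAP, CH2Cl2). Phenol 19 is deprotonated with MeLi and exchanged with t-BuLi (THF, −78 °C) to the O,C-dilithio species F2, which is acylated by F1; work-up with aqueous NH4Cl gives chalcone 28, now isolated. Ring C is then closed without facial control (NaOAc, EtOH, 60 °C), which should give 29 together with its C2 epimer F3. The two diastereomers are separated by preparative HPLC on a chiral stationary phase, and F3 is returned to the same equilibrating conditions. The fallback comes back to the route at 29.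

2. Step 7. β-Hydride elimination from the alkylpalladium intermediate, or stalled transmetalation at the doubly ortho-substituted arylpalladium centre, may starve the coupling. The fallback reverses the polarity and uses no palladium; it sets out from alcohol 8 and from aryllithium 12 (made from 11 as in step 6). Alcohol 8 is converted at −78 °C into the triflate F4 (Tf2O, 2,6-lutidine, CH2Cl2), which is added to 12 in THF at −78 °C; SN2 alkylation of the aryllithium gives 15 directly. The fallback comes back to the route at 15 and makes 9 and 13 unnecessary.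

3. Step 9. Acid may add a freed phenolic hydroxyl across the isopropenyl group (chroman formation) or cause protodeiodination while the acetals are cleaved. The fallback replaces the acid-labile acetals by ones cleaved with fluoride and sets out from 10. Diol 10 is converted into the bis-SEM ether F5 (SEMCl, iPr2NEt, CH2Cl2). Lithiation with n-BuLi gives the aryllithium F6, and iodine gives the iodide F7. Negishi coupling with 14 under the conditions of step 7 gives the coupling product F8. A second lithiation gives the aryllithium F9, and 1,2-diiodoethane gives the iodide F10. Both SEM groups are then removed with TBAF in DMPU at 60 °C, with no acid present, to give 18. The fallback comes back to the route at 18.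

**Further compounds**

F1 | step 14 | (2E)-3-{2,4-bis[tri(propan-2-yl)silyloxy]phenyl}-N-methoxy-N-methylprop-2-enamide | CON(C)C(=O)/C=C/c1ccc(O[Si](C(C)C)(C(C)C)C(C)C)cc1O[Si](C(C)C)(C(C)C)C(C)C
F2 | step 14 | O,C-dilithio species from 19 (lithium phenoxide with lithium in place of iodine) | C=C(C)[C@H](CC=C(C)C)Cc1c(O[Si](C(C)C)(C(C)C)C(C)C)cc(OC)c([Li])c1O[Li]
F3 | step 14 | (2R)-2-{2,4-bis[tri(propan-2-yl)silyloxy]phenyl}-5-methoxy-8-[(2R)-5-methyl-2-(prop-1-en-2-yl)hex-4-enyl]-7-[tri(propan-2-yl)silyloxy]-2,3-dihydro-4H-chromen-4-one | C=C(C)[C@H](CC=C(C)C)Cc1c(O[Si](C(C)C)(C(C)C)C(C)C)cc(OC)c2c1O[C@@H](c1ccc(O[Si](C(C)C)(C(C)C)C(C)C)cc1O[Si](C(C)C)(C(C)C)C(C)C)CC2=O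
F4 | step 7 | [(2S)-5-methyl-2-(prop-1-en-2-yl)hex-4-enyl] trifluoromethanesulfonate | C=C(C)[C@H](CC=C(C)C)COS(=O)(=O)C(F)(F)F
F5 | step 9 | 1-methoxy-3,5-bis{[2-(trimethylsilyl)ethoxy]methoxy}benzene | COc1cc(OCOCC[Si](C)(C)C)cc(OCOCC[Si](C)(C)C)c1
F6 | step 9 | (4-methoxy-2,6-bis{[2-(trimethylsilyl)ethoxy]methoxy}phenyl)lithium | COc1cc(OCOCC[Si](C)(C)C)c([Li])c(OCOCC[Si](C)(C)C)c1
F7 | step 9 | 2-iodo-5-methoxy-1,3-bis{[2-(trimethylsilyl)ethoxy]methoxy}benzene | COc1cc(OCOCC[Si](C)(C)C)c(I)c(OCOCC[Si](C)(C)C)c1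
F8 | step 9 | 5-methoxy-2-[(2R)-5-methyl-2-(prop-1-en-2-yl)hex-4-enyl]-1,3-bis{[2-(trimethylsilyl)ethoxy]methoxy}benzene | C=C(C)[C@H](CC=C(C)C)Cc1c(OCOCC[Si](C)(C)C)cc(OC)cc1OCOCC[Si](C)(C)C
F9 | step 9 | 4-lithio derivative of F8 (lithium between OSEM and OMe) | C=C(C)[C@H](CC=C(C)C)Cc1c(OCOCC[Si](C)(C)C)cc(OC)c([Li])c1OCOCC[Si](C)(C)C
F10 | step 9 | 4-iodo-5-methoxy-2-[(2R)-5-methyl-2-(prop-1-en-2-yl)hex-4-enyl]-1,3-bis{[2-(trimethylsilyl)ethoxy]methoxy}benzene | C=C(C)[C@H](CC=C(C)C)Cc1c(OCOCC[Si](C)(C)C)cc(OC)c(I)c1OCOCC[Si](C)(C)C
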